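**Retrosynthetic overview**

1. Atrovirinone ⇒ its bis(triisopropylsilyl) ether; the last step only frees the two phenols.
2. Quinone ring (C1=O, C2–OAr, C3–OMe, C4=O, C5 and C6 prenylated) ⇒ disconnect C2–C3. Both carbons are α to a ring carbonyl and carry an ether oxygen, so at the hydroquinone level the ring is the α,α'-coupled form of a (Z)-hex-3-ene-2,5-dione. The bond is closed by anodic coupling of the two enol-ether termini of an acyclic bis(silyl enol ether), with aromatisation and oxidation to the quinone in the same cell.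
3. (Z)-Enedione ⇒ 2,5-bis(alkoxymethyl)-3,4-diprenylfuran by singlet-oxygen ring opening. Furan C2–C5 become quinone C1, C6, C5 and C4, the two furylmethyl carbons become C2 and C3, and the furan is the temporary ring that fixes the cis geometry.
4. Furan ⇒ Mitsunobu union of a furylmethanol with the free phenol of bis-silylated methyl 2,4,6-trihydroxybenzoate; furylmethanol ⇒ 3,4-diprenylfuran (two α-lithiations) ⇒ furan-3,4-diyldimethanol and an isobutenyl Grignard reagent.
5. Ring order: the furan and the benzoate ring are bought; the furan is opened in step 7 and the quinone ring, the only ring made, is closed in step 9.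

Key step: step 9

Remark on the chemistry: the target has no stereocentre. The only stereochemical element carried through is the Z geometry of the tetrasubstituted alkene in 13 and 14, inherited from the furan. The enol-ether geometry drawn for 14 is the expected one and has no bearing on the outcome. Intermediates 12 and 15 are racemic or diastereomeric transients and are drawn without configuration.

**Route**

Step 1
Reactants: 1 furan-3,4-diyldimethanol
Product: 2 3,4-bis(bromomethyl)furan
Conditions: PBr3, pyridine (cat.), Et2O, 0 °C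
Reagents that add atoms: phosphorus tribromide, BrP(Br)Br
Why: Substitution of the two primary furylmethyl alcohols by bromide via their phosphite esters (SN2) is standard for this diol and leaves the furan untouched at 0 °C.

Step 2
Reactants: 2 3,4-bis(bromomethyl)furan; 3 (2-methylprop-1-en-1-yl)magnesium bromide
Product: 4 3,4-bis(3-methylbut-2-en-1-yl)furan
Conditions: 3 (2.4 equiv), CuI (10 mol %), THF, −30 °C to rt
Reagents that add atoms: none
Why: Copper-catalysed Kumada-type sp2–sp3 coupling of an alkenyl Grignard reagent with a benzylic-type bromide builds both prenyl groups at once and avoids the allyl transposition of prenyl metals.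

Step 3
Reactants: 4 3,4-bis(3-methylbut-2-en-1-yl)furan
Product: 6 2-(methoxymethyl)-3,4-bis(3-methylbut-2-en-1-yl)furan, via furyllithium 5 (not isolated)
Conditions: n-BuLi (1.05 equiv), THF, −78 to 0 °C; MOMCl, −78 °C to rt
Reagents that add atoms: chloromethyl methyl ether, COCCl
Why: α-Lithiation of the furan (the two α-positions are equivalent by symmetry) followed by SN2 alkylation of the furyllithium with the chloromethyl ether.

Step 4
Reactants: 6 2-(methoxymethyl)-3,4-bis(3-methylbut-2-en-1-yl)furan
Product: 8 [5-(methoxymethyl)-3,4-bis(3-methylbut-2-en-1-yl)furan-2-yl]methanol, via furyllithium 7 (not isolated)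
Conditions: n-BuLi (1.1 equiv), THF, −78 to 0 °C; (CH2O)n, −78 °C to rt; H2O quench
Reagents that add atoms: formaldehyde (as paraformaldehyde), C=O
Why: Second α-lithiation at the only remaining ring C–H and 1,2-addition of the furyllithium to formaldehyde (hydroxymethylation).

Step 5
Reactants: 9 methyl 2,4,6-trihydroxybenzoate
Product: 10 methyl 2-hydroxy-4,6-bis[(triisopropylsilyl)oxy]benzoate
Conditions: TIPSCl (2.1 equiv), imidazole, DMF, 0 °C to rt
Reagents that add atoms: chlorotriisopropylsilane, CC(C)[Si](Cl)(C(C)C)C(C)C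
Why: Selective phenol silylation: the 4-OH and one ortho OH should react, while the last OH, hydrogen-bonded to the ester carbonyl, should stay free as in related partial protections of 2,4,6-trihydroxybenzoyl compounds.

Step 6
Reactants: 8 [5-(methoxymethyl)-3,4-bis(3-methylbut-2-en-1-yl)furan-2-yl]methanol; 10 methyl 2-hydroxy-4,6-bis[(triisopropylsilyl)oxy]benzoate
Product: 11 methyl 2-{[5-(methoxymethyl)-3,4-bis(3-methylbut-2-en-1-yl)furan-2-yl]methoxy}-4,6-bis[(triisopropylsilyl)oxy]benzoate
Conditions: PPh3, DIAD, THF, 0 °C to rt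
Reagents that add atoms: none
Why: Mitsunobu etherification of a primary alcohol with a salicylate-type phenol forms the aryl furylmethyl ether under neutral conditions that the acid-sensitive, electron-rich furan tolerates.

Step 7
Reactants: 11 methyl 2-{[5-(methoxymethyl)-3,4-bis(3-methylbut-2-en-1-yl)furan-2-yl]methoxy}-4,6-bis[(triisopropylsilyl)oxy]benzoate
Product: 13 methyl 2-{[(3Z)-6-methoxy-2,5-dioxo-3,4-bis(3-methylbut-2-en-1-yl)hex-3-en-1-yl]oxy}-4,6-bis[(triisopropylsilyl)oxy]benzoate, via furan endoperoxide 12 (not isolated)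
Conditions: O2 (1 equiv uptake), tetraphenylporphyrin (cat.), visible light, CH2Cl2, −78 °C; then Me2S, −78 °C to rt
Reagents that add atoms: oxygen, O=O
Why: [4+2] cycloaddition of singlet oxygen to the tetraalkylfuran, expected to be far faster than the Schenck ene reaction of the trisubstituted prenyl alkenes, followed by reductive O–O cleavage of the endoperoxide with Me2S gives the cis-enedione with the Z geometry of the furan ring.

Step 8
Reactants: 13 methyl 2-{[(3Z)-6-methoxy-2,5-dioxo-3,4-bis(3-methylbut-2-en-1-yl)hex-3-en-1-yl]oxy}-4,6-bis[(triisopropylsilyl)oxy]benzoate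
Product: 14 methyl 2-{[(1Z,3Z,5Z)-2,5-bis[(tert-butyldimethylsilyl)oxy]-6-methoxy-3,4-bis(3-methylbut-2-en-1-yl)hexa-1,3,5-trien-1-yl]oxy}-4,6-bis[(triisopropylsilyl)oxy]benzoate
Conditions: TBSOTf (2.5 equiv), Et3N (4 equiv), CH2Cl2, −78 to 0 °C; non-aqueous work-up, used crude
Reagents that add atoms: tert-butyldimethylsilyl trifluoromethanesulfonate, CC(C)(C)[Si](C)(C)OS(=O)(=O)C(F)(F)F
Why: Soft enolisation (silyl triflate and amine) of both α-alkoxy ketones at their oxygen-substituted α'-methylene groups gives the cross-conjugated bis(silyl enol ether), and the excess amine should suppress the competing intramolecular aldol reaction.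

Step 9
Reactants: 14 methyl 2-{[(1Z,3Z,5Z)-2,5-bis[(tert-butyldimethylsilyl)oxy]-6-methoxy-3,4-bis(3-methylbut-2-en-1-yl)hexa-1,3,5-trien-1-yl]oxy}-4,6-bis[(triisopropylsilyl)oxy]benzoate
Product: 17 methyl 2-{[2-methoxy-4,5-bis(3-methylbut-2-en-1-yl)-3,6-dioxocyclohexa-1,4-dien-1-yl]oxy}-4,6-bis[(triisopropylsilyl)oxy]benzoate, via cyclohexenedione 15 (not isolated), via hydroquinone 16 (not isolated)
Conditions: reticulated vitreous carbon anode, Pt cathode, undivided cell, constant current (about 4.2 F/mol), LiClO4 (0.1 M), 2,6-lutidine, MeCN/MeOH 4:1, 0 °C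
Reagents that add atoms: none
Why: Proposed new method: anodic one-electron oxidation of the electron-rich 1-alkoxy-2-silyloxy alkene termini of 14 should give a radical cation in which the two enol-ether β-carbons (the future C2 and C3) are held within bonding distance by the Z-configured tetrasubstituted C5=C6 alkene, so that C2–C3 bond formation (6-endo-trig closure, formally the 1,6-closure of a hexatriene radical cation), loss of one silyl group to methanol, a second electron transfer and loss of the second silyl group give cyclohexenedione 15. Intermediate 15 should enolise under 2,6-lutidine to hydroquinone 16, which is oxidised at a lower potential than 14 and is therefore carried on to quinone 17 by two further electrons in the same cell. The closest known reaction types are the oxidative coupling of silyl enol ethers or ketone enolates to 1,4-diketones and the anodic cyclisation of enol-ether radical cations onto silyl enol ethers; what is new is the intramolecular α,α'-coupling of the bis(enol ether) of a 2-ene-1,4-dione with in-cell aromatisation to a quinone. No stereocentre has to be controlled, because the two sp3 centres of 15 are erased on enolisation. The step needs oxidation of the dioxygenated triene in the presence of two prenyl alkenes and the silylated aryl ring (secured by its oxidation potential, expected to lie roughly 1 V below that of a trisubstituted alkene) and six-ring C–C coupling in preference to methanol capture or five-ring closure (secured by the cis geometry inherited from the furan and by the aromatic stabilisation that drains 15 into 16).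

Step 10
Reactants: 17 methyl 2-{[2-methoxy-4,5-bis(3-methylbut-2-en-1-yl)-3,6-dioxocyclohexa-1,4-dien-1-yl]oxy}-4,6-bis[(triisopropylsilyl)oxy]benzoate
Product: 18 atrovirinone, methyl 2,4-dihydroxy-6-{[2-methoxy-4,5-bis(3-methylbut-2-en-1-yl)-3,6-dioxocyclohexa-1,4-dien-1-yl]oxy}benzoate
Conditions: HF·pyridine, THF/pyridine, 0 °C to rt
Reagents that add atoms: none
Why: Fluoride-mediated cleavage of the two aryl silyl ethers (Si–F bond formation) under mildly acidic conditions that should leave the quinone, its methoxy and aryloxy groups and the prenyl alkenes intact.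

**Compound list**

1 | furan-3,4-diyldimethanol | OCc1cocc1CO | starting material
2 | 3,4-bis(bromomethyl)furan | BrCc1cocc1CBr | intermediate
3 | (2-methylprop-1-en-1-yl)magnesium bromide | CC(C)=C[Mg]Br | starting material
4 | 3,4-bis(3-methylbut-2-en-1-yl)furan | CC(C)=CCc1cocc1CC=C(C)C | intermediate
5 | [3,4-bis(3-methylbut-2-en-1-yl)furan-2-yl]lithium | [Li]c1occ(CC=C(C)C)c1CC=C(C)C | intermediate
6 | 2-(methoxymethyl)-3,4-bis(3-methylbut-2-en-1-yl)furan | COCc1occ(CC=C(C)C)c1CC=C(C)C | intermediate
7 | [5-(methoxymethyl)-3,4-bis(3-methylbut-2-en-1-yl)furan-2-yl]lithium | [Li]c1oc(COC)c(CC=C(C)C)c1CC=C(C)C | intermediate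
8 | [5-(methoxymethyl)-3,4-bis(3-methylbut-2-en-1-yl)furan-2-yl]methanol | COCc1oc(CO)c(CC=C(C)C)c1CC=C(C)C | intermediate
9 | methyl 2,4,6-trihydroxybenzoate | COC(=O)c1c(O)cc(O)cc1O | starting material
10 | methyl 2-hydroxy-4,6-bis[(triisopropylsilyl)oxy]benzoate | COC(=O)c1c(O)cc(O[Si](C(C)C)(C(C)C)C(C)C)cc1O[Si](C(C)C)(C(C)C)C(C)C | intermediate
11 | methyl 2-{[5-(methoxymethyl)-3,4-bis(3-methylbut-2-en-1-yl)furan-2-yl]methoxy}-4,6-bis[(triisopropylsilyl)oxy]benzoate | COCc1oc(COc2cc(O[Si](C(C)C)(C(C)C)C(C)C)cc(O[Si](C(C)C)(C(C)C)C(C)C)c2C(=O)OC)c(CC=C(C)C)c1CC=C(C)C | intermediate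
12 | methyl 2-{[4-(methoxymethyl)-5,6-bis(3-methylbut-2-en-1-yl)-2,3,7-trioxabicyclo[2.2.1]hept-5-en-1-yl]methoxy}-4,6-bis[(triisopropylsilyl)oxy]benzoate (racemic; bridgehead configuration fixed by the bicycle) | COCC12OOC(COc3cc(O[Si](C(C)C)(C(C)C)C(C)C)cc(O[Si](C(C)C)(C(C)C)C(C)C)c3C(=O)OC)(O1)C(CC=C(C)C)=C2CC=C(C)C | intermediate
13 | methyl 2-{[(3Z)-6-methoxy-2,5-dioxo-3,4-bis(3-methylbut-2-en-1-yl)hex-3-en-1-yl]oxy}-4,6-bis[(triisopropylsilyl)oxy]benzoate | COCC(=O)/C(CC=C(C)C)=C(CC=C(C)C)\C(=O)COc1cc(O[Si](C(C)C)(C(C)C)C(C)C)cc(O[Si](C(C)C)(C(C)C)C(C)C)c1C(=O)OC | intermediate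
14 | methyl 2-{[(1Z,3Z,5Z)-2,5-bis[(tert-butyldimethylsilyl)oxy]-6-methoxy-3,4-bis(3-methylbut-2-en-1-yl)hexa-1,3,5-trien-1-yl]oxy}-4,6-bis[(triisopropylsilyl)oxy]benzoate | CO/C=C(\O[Si](C)(C)C(C)(C)C)/C(CC=C(C)C)=C(CC=C(C)C)\C(O[Si](C)(C)C(C)(C)C)=C\Oc1cc(O[Si](C(C)C)(C(C)C)C(C)C)cc(O[Si](C(C)C)(C(C)C)C(C)C)c1C(=O)OC | intermediate
15 | methyl 2-{[6-methoxy-2,5-dioxo-3,4-bis(3-methylbut-2-en-1-yl)cyclohex-3-en-1-yl]oxy}-4,6-bis[(triisopropylsilyl)oxy]benzoate (transient mixture of diastereomers) | COC1C(Oc2cc(O[Si](C(C)C)(C(C)C)C(C)C)cc(O[Si](C(C)C)(C(C)C)C(C)C)c2C(=O)OC)C(=O)C(CC=C(C)C)=C(CC=C(C)C)C1=O | intermediate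
16 | methyl 2-[2,5-dihydroxy-6-methoxy-3,4-bis(3-methylbut-2-en-1-yl)phenoxy]-4,6-bis[(triisopropylsilyl)oxy]benzoate | COc1c(O)c(CC=C(C)C)c(CC=C(C)C)c(O)c1Oc1cc(O[Si](C(C)C)(C(C)C)C(C)C)cc(O[Si](C(C)C)(C(C)C)C(C)C)c1C(=O)OC | intermediate
17 | methyl 2-{[2-methoxy-4,5-bis(3-methylbut-2-en-1-yl)-3,6-dioxocyclohexa-1,4-dien-1-yl]oxy}-4,6-bis[(triisopropylsilyl)oxy]benzoate | COC(=O)c1c(O[Si](C(C)C)(C(C)C)C(C)C)cc(O[Si](C(C)C)(C(C)C)C(C)C)cc1OC1=C(OC)C(=O)C(CC=C(C)C)=C(CC=C(C)C)C1=O | intermediate
18 | atrovirinone, methyl 2,4-dihydroxy-6-{[2-methoxy-4,5-bis(3-methylbut-2-en-1-yl)-3,6-dioxocyclohexa-1,4-dien-1-yl]oxy}benzoate | COC(=O)c1c(O)cc(O)cc1OC1=C(OC)C(=O)C(CC=C(C)C)=C(CC=C(C)C)C1=O | target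

**Step count and risks**

Total step count: 10. Longest linear sequence: 9 steps (steps 1–4 and 6–10); step 5 is a one-step side branch.

Steps most likely to fail:

Step 9 (proposed new method). The radical cation may be captured by methanol, may close to a five-membered ring, or the enol ethers may be solvolysed before they are oxidised, so that six-ring C–C coupling is lost. The fallback uses known pericyclic and dehydrogenation chemistry and sets out from 14. Heating 14 (toluene, 110 °C, sealed tube) should bring about the thermal disrotatory 6π-electrocyclisation of the (Z,Z,Z)-triene, whose alkoxy termini point outward. This forms the same C2–C3 bond and gives the racemic cis-configured methyl 2-{[2,5-bis[(tert-butyldimethylsilyl)oxy]-6-methoxy-3,4-bis(3-methylbut-2-en-1-yl)cyclohexa-2,4-dien-1-yl]oxy}-4,6-bis[(triisopropylsilyl)oxy]benzoate F1. Dehydrogenation with DDQ (benzene, rt) should give the aromatic methyl 2-[2,5-bis[(tert-butyldimethylsilyl)oxy]-6-methoxy-3,4-bis(3-methylbut-2-en-1-yl)phenoxy]-4,6-bis[(triisopropylsilyl)oxy]benzoate F2. Global desilylation (Bu4NF/AcOH, THF, 0 °C) should give methyl 2-[2,5-dihydroxy-6-methoxy-3,4-bis(3-methylbut-2-en-1-yl)phenoxy]-4,6-dihydroxybenzoate F3, which Ag2O (Et2O, rt) should oxidise to the quinone. The fallback comes back to the route at 18.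

Step 7. Ene oxidation of the prenyl alkenes by singlet oxygen, or aldol closure of the enedione during the reductive work-up, may compete with clean ring opening. The fallback sets out from 11 and replaces the cycloaddition by a two-electron anodic alkoxylation (Clauson-Kaas reaction: carbon anode, Et4NOTs, MeOH, −20 °C, run at the potential of the furan). It should give the storable masked enedione methyl 2-{[2,5-dimethoxy-5-(methoxymethyl)-3,4-bis(3-methylbut-2-en-1-yl)-2,5-dihydrofuran-2-yl]methoxy}-4,6-bis[(triisopropylsilyl)oxy]benzoate F4 as a cis/trans mixture. Mild hydrolysis (aqueous acetone, pyridinium tosylate cat., 0 °C) should release the cis-enedione. The fallback comes back to the route at 13.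

Step 8. Intramolecular aldol closure to a 4-hydroxycyclopentenone, or γ-deprotonation at a prenyl methylene, may outrun double O-silylation. The fallback sets out from 13 and bypasses both the silyl enol ether and the electrolysis. Inverse addition of 13 to LiN(SiMe3)2 (2.3 equiv, THF, −78 °C) should give the dilithium dienolate. CuCl2 (2.2 equiv, DMF, −78 to 0 °C; Saegusa-type oxidative enolate coupling) should couple it to 15, which is isolated after enolisation as hydroquinone 16. Oxidation with Ag2O (Et2O, rt) should then give the quinone. The fallback comes back to the route at 17 and makes no compound outside the list.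

**Further compounds**

F1 | step 9 | methyl 2-{[2,5-bis[(tert-butyldimethylsilyl)oxy]-6-methoxy-3,4-bis(3-methylbut-2-en-1-yl)cyclohexa-2,4-dien-1-yl]oxy}-4,6-bis[(triisopropylsilyl)oxy]benzoate, cis, racemic (one enantiomer drawn) | CO[C@@H]1[C@H](Oc2cc(O[Si](C(C)C)(C(C)C)C(C)C)cc(O[Si](C(C)C)(C(C)C)C(C)C)c2C(=O)OC)C(O[Si](C)(C)C(C)(C)C)=C(CC=C(C)C)C(CC=C(C)C)=C1O[Si](C)(C)C(C)(C)C
F2 | step 9 | methyl 2-[2,5-bis[(tert-butyldimethylsilyl)oxy]-6-methoxy-3,4-bis(3-methylbut-2-en-1-yl)phenoxy]-4,6-bis[(triisopropylsilyl)oxy]benzoate | COc1c(O[Si](C)(C)C(C)(C)C)c(CC=C(C)C)c(CC=C(C)C)c(O[Si](C)(C)C(C)(C)C)c1Oc1cc(O[Si](C(C)C)(C(C)C)C(C)C)cc(O[Si](C(C)C)(C(C)C)C(C)C)c1C(=O)OC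
F3 | step 9 | methyl 2-[2,5-dihydroxy-6-methoxy-3,4-bis(3-methylbut-2-en-1-yl)phenoxy]-4,6-dihydroxybenzoate | COc1c(O)c(CC=C(C)C)c(CC=C(C)C)c(O)c1Oc1cc(O)cc(O)c1C(=O)OC
F4 | step 7 | methyl 2-{[2,5-dimethoxy-5-(methoxymethyl)-3,4-bis(3-methylbut-2-en-1-yl)-2,5-dihydrofuran-2-yl]methoxy}-4,6-bis[(triisopropylsilyl)oxy]benzoate, cis/trans mixture | COCC1(OC)OC(OC)(COc2cc(O[Si](C(C)C)(C(C)C)C(C)C)cc(O[Si](C(C)C)(C(C)C)C(C)C)c2C(=O)OC)C(CC=C(C)C)=C1CC=C(C)C
F0 | step 8 | none | none
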